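**Plan**
- Retrosynthesis: first the four phenol O–H bonds (back to methyl ethers); then the tether bonds C4–C5 and C10–C11 together (chain numbered C1–C14 from ring A to ring B); last the ring–C1 bond of the four-carbon arm that remains.
- Enabling feature: the molecule is twofold symmetric about the midpoint of C7–C8. Rings A and B with their spacers C1–C4 and C11–C14 are identical, and C5–C10 is a bare hexamethylene core, so C4–C5 and C10–C11 are one bond made twice.
- Forward: the arm (ring plus C1–C4) is made from an aryl Grignard reagent and 1,4-dibromobutane. A three-component, twofold Cu-catalysed alkyl–alkyl coupling of the C5–C10 di-Grignard reagent with two arms follows; its second turnover joins a four-carbon aryl arm to the ten-carbon aryl chain. Global demethylation ends the route.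
- No ring is built: both benzene rings are bought with the 1,3,5-pattern in place. The helpers are the O-methyl groups (removed in step 3) and the C–Br/C–Mg activation (consumed in the couplings).
- Stereochemistry: the target has no stereocentre and no stereogenic double bond, so nothing has to be set.

Key step: step 2

Remark: Grignard reagents are drawn as monomeric RMgBr species and their spent form is taken as magnesium bromide.

**Step 1**
Reactants: 1 1-bromo-3,5-dimethoxybenzene; 2 1,4-dibromobutane
Product: 4 1-(4-bromobutyl)-3,5-dimethoxybenzene, via aryl Grignard 3 (not isolated)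
Conditions: Mg, I2 (cat.), THF, reflux; then add to 2 (4 equiv), Li2CuCl4 (3 mol %), THF, −10 °C → rt
Reagents that add atoms: none
Why: Magnesium insertion into the aryl C–Br bond gives 3, which under Li2CuCl4 catalysis (Kochi-type copper-catalysed Grignard–alkyl halide cross-coupling) should displace one primary bromide of 2; the fourfold excess of 2 should hold back a second substitution and the aryl methyl ethers are inert.

**Step 2**
Reactants: 5 1,6-dibromohexane; 4 1-(4-bromobutyl)-3,5-dimethoxybenzene (2.1 equiv)
Product: 8 1,14-bis(3,5-dimethoxyphenyl)tetradecane, via di-Grignard 6 (not isolated), via monoadduct Grignard 7 (not isolated)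
Conditions: Mg (excess), THF, 45 °C (5 → 6); then add slowly to 4, Li2CuCl4 (5 mol %), NMP (4 equiv), THF, 0 °C → rt
Reagents that add atoms: none
Why: Each C–Mg terminus of 6 transmetalates to copper to give an alkylcuprate, which displaces bromide from the primary C–Br of 4 in an SN2-type oxidative addition and then undergoes reductive elimination from Cu(III), forming a C(sp3)–C(sp3) bond and returning the catalyst. The first turnover gives the ten-carbon aryl Grignard reagent 7, whose remaining C–Mg end couples with a second molecule of 4 in the same way, so that this second turnover joins the four-carbon aryl arm to the ten-carbon aryl chain and completes the tetradecane tether. The closest known reaction type is the Li2CuCl4-catalysed Kochi coupling of primary alkyl Grignard reagents with primary alkyl bromides in THF/NMP, including twofold couplings of α,ω-di-Grignard reagents used to assemble long α,ω-difunctional alkanes. No ring is closed and no stereocentre is created, the product being achiral. The step needs cross-coupling to win over bromine–magnesium exchange, homocoupling, β-hydride elimination and stalling at the mono-adduct; the unhindered primary bromide of 4, the absence of any other electrophilic or acidic group (the aryl methyl ethers are inert), the slow addition of 6 to an excess of 4 and the NMP additive should secure this. Because the two ends of 6 and the two arms are identical by symmetry, no differentiation of termini is required.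

**Step 3**
Reactants: 8 1,14-bis(3,5-dimethoxyphenyl)tetradecane
Product: 10 bisnorstriatol, via tetrakis(dibromoboryl) ether 9 (not isolated)
Conditions: BBr3 (8 equiv), CH2Cl2, −78 °C → rt; then H2O, 0 °C
Reagents that add atoms: none
Why: BBr3 complexes each ether oxygen and bromide attacks the methyl group in an SN2 step (Lewis-acid aryl methyl ether cleavage) to give 9 and bromomethane; aqueous work-up should hydrolyse the B–O bonds to the tetraphenol while the saturated chain stays untouched.

**Compound list**
1 | 1-bromo-3,5-dimethoxybenzene | COc1cc(Br)cc(OC)c1 | starting material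
2 | 1,4-dibromobutane | BrCCCCBr | starting material
3 | (3,5-dimethoxyphenyl)magnesium bromide (aryl Grignard; formed in the flask) | COc1cc([Mg]Br)cc(OC)c1 | intermediate
4 | 1-(4-bromobutyl)-3,5-dimethoxybenzene | COc1cc(CCCCBr)cc(OC)c1 | intermediate
5 | 1,6-dibromohexane | BrCCCCCCBr | starting material
6 | hexane-1,6-diylbis(magnesium bromide) (di-Grignard; formed in the flask) | Br[Mg]CCCCCC[Mg]Br | intermediate
7 | [10-(3,5-dimethoxyphenyl)decyl]magnesium bromide (monoadduct Grignard; formed in the flask) | COc1cc(CCCCCCCCCC[Mg]Br)cc(OC)c1 | intermediate
8 | 1,14-bis(3,5-dimethoxyphenyl)tetradecane | COc1cc(CCCCCCCCCCCCCCc2cc(OC)cc(OC)c2)cc(OC)c1 | intermediate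
9 | 1,14-bis[3,5-bis(dibromoboryloxy)phenyl]tetradecane (formed in the flask) | BrB(Br)Oc1cc(OB(Br)Br)cc(CCCCCCCCCCCCCCc2cc(OB(Br)Br)cc(OB(Br)Br)c2)c1 | intermediate
10 | bisnorstriatol, 5,5'-(tetradecane-1,14-diyl)bis(benzene-1,3-diol) | Oc1cc(O)cc(CCCCCCCCCCCCCCc2cc(O)cc(O)c2)c1 | target

**Totals**
Total step count: 3. Longest linear sequence: 3 steps (1 → 4 → 8 → 10).

**Steps most likely to fail**

Step 2. Wurtz-type self-coupling during magnesium insertion into 5 and bromine–magnesium exchange between 6 or 7 and 4 would scramble the chain length. The sequence may also stall after the first C–C bond formation. Either process would leave products that differ from 8 only in the number of CH2 groups and would be hard to remove. Fallback, from 4 back to 8: hexa-1,5-diyne (commercial, handled as a cold solution) is deprotonated twice with n-BuLi in THF at −78 °C to give 1,6-dilithiohexa-1,5-diyne F1. This is alkylated at both ends with 4 (2.1 equiv) in THF/DMPU, −78 °C → rt, which should give 1,14-bis(3,5-dimethoxyphenyl)tetradeca-5,9-diyne F2. An SN2 alkylation of an acetylide cannot scramble chain length, and the polar diyne should be easy to separate from unreacted 4. Hydrogenation of F2 (H2, Pd/C, EtOAc) should then give 8.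

Step 1. The remaining C–Br end of the product may undergo a second substitution, the aryl Grignard reagent may homocouple oxidatively, and the aryl–copper species may couple sluggishly. The product would then be hard to free from excess 2. Fallback, from 1 back to 4: Sonogashira coupling of 1 with but-3-yn-1-ol (PdCl2(PPh3)2, CuI, Et3N, 80 °C) should give 4-(3,5-dimethoxyphenyl)but-3-yn-1-ol F3. Hydrogenation (H2, Pd/C, EtOH) should give 4-(3,5-dimethoxyphenyl)butan-1-ol F4. An Appel reaction (CBr4, PPh3, CH2Cl2, 0 °C) should convert the primary alcohol into bromide 4.

Step 3. Cleavage of the four methyl ethers may be incomplete, and the electron-rich rings may be brominated or degraded under the Lewis-acidic conditions. Partly methylated phenols would be hard to separate from the poorly soluble product. Fallback, from 2 to 10, with benzyl in place of methyl protection so that the last step is a neutral hydrogenolysis: purchased 1,3-bis(benzyloxy)-5-bromobenzene (Brc1cc(OCc2ccccc2)cc(OCc2ccccc2)c1) is converted with Mg in THF into [3,5-bis(benzyloxy)phenyl]magnesium bromide F5. Coupling of F5 with 2 under the conditions of step 1 should give 1,3-bis(benzyloxy)-5-(4-bromobutyl)benzene F6. Twofold coupling of F6 with di-Grignard 6 (from 5) under the conditions of step 2 should pass through {10-[3,5-bis(benzyloxy)phenyl]decyl}magnesium bromide F7 and give 1,14-bis[3,5-bis(benzyloxy)phenyl]tetradecane F8. Hydrogenolysis of F8 (H2, Pd/C, EtOAc/EtOH) should remove all four benzyl groups and give 10.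

**Further compounds**
F1 | step 2 | 1,6-dilithiohexa-1,5-diyne | [Li]C#CCCC#C[Li]
F2 | step 2 | 1,14-bis(3,5-dimethoxyphenyl)tetradeca-5,9-diyne | COc1cc(CCCCC#CCCC#CCCCCc2cc(OC)cc(OC)c2)cc(OC)c1
F3 | step 1 | 4-(3,5-dimethoxyphenyl)but-3-yn-1-ol | COc1cc(C#CCCO)cc(OC)c1
F4 | step 1 | 4-(3,5-dimethoxyphenyl)butan-1-ol | COc1cc(CCCCO)cc(OC)c1
F5 | step 3 | [3,5-bis(benzyloxy)phenyl]magnesium bromide | Br[Mg]c1cc(OCc2ccccc2)cc(OCc2ccccc2)c1
F6 | step 3 | 1,3-bis(benzyloxy)-5-(4-bromobutyl)benzene | BrCCCCc1cc(OCc2ccccc2)cc(OCc2ccccc2)c1
F7 | step 3 | {10-[3,5-bis(benzyloxy)phenyl]decyl}magnesium bromide | Br[Mg]CCCCCCCCCCc1cc(OCc2ccccc2)cc(OCc2ccccc2)c1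
F8 | step 3 | 1,14-bis[3,5-bis(benzyloxy)phenyl]tetradecane | c1ccccc1COc1cc(OCc2ccccc2)cc(CCCCCCCCCCCCCCc2cc(OCc3ccccc3)cc(OCc3ccccc3)c2)c1
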